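**Retrosynthetic overview**

1. Target gibberellin 28 ⇐ hydrolysis of diester 26 ⇐ one-step ring contraction of the 13-oxo-16-methylene bicyclo[2.2.2]octane 25: a C-13 ketyl adds to C-16 and the C12–C16 bond opens.
2. Enabling feature: in 25 the six-membered ring C8–C14–C13–C12–C16–C15 holds the C-13 carbonyl and the exocyclic C16=C17 alkene on neighbouring bridges, both bonded to bridgehead C-12 (rigid β,γ-enone, p orbitals facing). Moving C-16 from C-12 to C-13 contracts this ring to ring D (C8, C14, C13, C16, C15) and creates the 13-OH and the 16-methylene at once.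
3. 25 ⇐ enol ether hydrolysis, Wittig, SmI2 demethoxylation ⇐ 22 ⇐ oxidative dearomatisation/intramolecular Diels–Alder of phenol 20, which closes ring B and the bicyclo[2.2.2]octene (C8–C9, C11–C12) onto the finished ring A lactone.
4. 20 ⇐ α-arylation (C6–C8) of lactone ester 13 with aryl bromide 18; 13 ⇐ vinyl addition/lactonisation of cyclohexanone 9 ⇐ aldol ring closure ⇐ Wacker oxidation ⇐ Ir-catalysed asymmetric allylic alkylation (C4–C5).
5. Order of ring formation: ring A, then the 19,10-lactone, then ring B together with the bicyclo[2.2.2] precursor of rings C and D, last ring D by contraction.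

Key step: step 18

Remark: locants C-1 to C-19 are the gibberellane numbers of the target; in 22–25 C-16 is still bonded to C-12. Compounds 1, 2, 4 and 14 are taken as commercially available.

Assumption: C-6 (α to the C-7 ester) is epimerisable. Step 12 is expected to give both C-6 epimers; they are carried on together, drawn with the C-6 configuration of the target, and converged by the ethoxide equilibration at the start of step 19.

**Route**

Step 1
Reactants: 1 tert-butyl(but-3-en-1-yloxy)dimethylsilane; 2 allyl methyl carbonate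
Product: 3 (E)-5-(tert-butyldimethylsilyloxy)pent-2-en-1-yl methyl carbonate
Conditions: second-generation Grubbs catalyst (3 mol%), 2 (3 equiv), CH2Cl2, 40 °C
Reagents that add atoms: none
Why: Olefin cross-metathesis of two terminal alkenes, driven by loss of ethylene, should give mainly the E-disubstituted allylic carbonate.

Step 2
Reactants: 3 (E)-allylic carbonate; 4 diethyl 2-(2,2-diethoxyethyl)malonate
Product: 5 diethyl 2-[(3S)-5-(tert-butyldimethylsilyloxy)pent-1-en-3-yl]-2-(2,2-diethoxyethyl)malonate
Conditions: [Ir(cod)Cl]2 (2 mol%), (Ra,R,R)-BINOL N,N-bis(1-phenylethyl)phosphoramidite (4 mol%), TBD (8 mol%), THF, 50 °C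
Reagents that add atoms: none
Why: Iridium-catalysed branched-selective asymmetric allylic alkylation: the malonate attacks the substituted terminus of the π-allyl iridium complex, and the ligand antipode is chosen so that the accepted model gives (S) at C-5, the only stereocentre brought in from outside.

Step 3
Reactants: 5 allylated malonate
Product: 6 diethyl 2-[(3R)-1-(tert-butyldimethylsilyloxy)-4-oxopentan-3-yl]-2-(2,2-diethoxyethyl)malonate
Conditions: PdCl2 (10 mol%), CuCl, O2 (1 atm), DMF/H2O 7:1, rt
Reagents that add atoms: water, O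
Why: Tsuji–Wacker oxidation puts oxygen on the internal carbon of the vinyl group and gives the methyl ketone (C-10 carbonyl, C-1 methyl); silyl ether, acetal and esters are inert and C-5 is not touched.

Step 4
Reactants: 6 methyl ketone acetal
Product: 8 diethyl (2R)-2-[2-(tert-butyldimethylsilyloxy)ethyl]-3-oxocyclohex-4-ene-1,1-dicarboxylate, via keto aldehyde 7 (not isolated)
Conditions: I2 (10 mol%), acetone, rt; then pyrrolidine (0.3 equiv), AcOH, toluene, 60 °C
Reagents that add atoms: none
Why: Iodine-catalysed transacetalisation frees the aldehyde without cleaving the silyl ether, and the amine-catalysed intramolecular aldol condensation through the less hindered methyl enamine can close only the six-membered ring A; C-5, next to the quaternary C-4, should not be enolised.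

Step 5
Reactants: 8 cyclohexenone
Product: 9 diethyl (2R)-2-[2-(tert-butyldimethylsilyloxy)ethyl]-3-oxocyclohexane-1,1-dicarboxylate
Conditions: H2 (1 atm), Pd/C, EtOAc, rt
Reagents that add atoms: none
Why: Heterogeneous hydrogenation saturates only the conjugated C1=C2 bond; no stereocentre is formed.

Step 6
Reactants: 9 cyclohexanone
Product: 11 ethyl 8-[2-(tert-butyldimethylsilyloxy)ethyl]-5-ethenyl-7-oxo-6-oxabicyclo[3.2.1]octane-1-carboxylate, via hydroxy diester alkoxide 10 (not isolated)
Conditions: CH2=CHMgBr, LaCl3·2LiCl, THF, −78 to 0 °C; NH4Cl work-up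
Reagents that add atoms: vinylmagnesium bromide, C=C[Mg]Br
Why: In this Grignard addition the axial ester on C-4 blocks axial approach to C-10, so the vinyl group enters equatorially, trans to the C-5 side chain; the axial alkoxide then closes the γ-lactone onto the cis ester, which fixes C-10 and C-4 relative to C-5.

Step 7
Reactants: 11 silyl ether lactone
Product: 12 2-[1-(ethoxycarbonyl)-5-ethenyl-7-oxo-6-oxabicyclo[3.2.1]octan-8-yl]acetic acid
Conditions: Jones reagent (CrO3, H2SO4, H2O), acetone, 0 °C
Reagents that add atoms: water, O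
Why: Jones oxidation removes the primary silyl ether and oxidises the alcohol through the aldehyde hydrate to the acid before it can lactonise onto an ester; the bridgehead lactone and the vinyl group are inert.

Step 8
Reactants: 12 carboxylic acid
Product: 13 ethyl 2-[1-(ethoxycarbonyl)-5-ethenyl-7-oxo-6-oxabicyclo[3.2.1]octan-8-yl]acetate
Conditions: EtI, K2CO3, DMF, rt
Reagents that add atoms: iodoethane, CCI
Why: SN2 O-alkylation of the carboxylate under mild base leaves lactone and vinyl group unchanged.

Step 9
Reactants: 14 3-bromo-2-hydroxy-5-methoxybenzaldehyde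
Product: 15 3-bromo-2,5-dimethoxybenzaldehyde
Conditions: MeI, K2CO3, DMF, rt
Reagents that add atoms: iodomethane, CI
Why: Williamson etherification of the phenol; the aldehyde is not affected.

Step 10
Reactants: 15 3-bromo-2,5-dimethoxybenzaldehyde
Product: 17 3-bromo-2,5-dimethoxyphenol, via aryl formate 16 (not isolated)
Conditions: mCPBA, CH2Cl2, 0 °C to rt; then K2CO3 (cat.), MeOH
Reagents that add atoms: 3-chloroperoxybenzoic acid, OOC(=O)c1cccc(Cl)c1
Why: In this Dakin-type Baeyer–Villiger oxidation the electron-rich aryl group migrates and the formate is methanolysed, which places the free hydroxyl next to the flanked methoxy group as the later dearomatisation requires.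

Step 11
Reactants: 17 3-bromo-2,5-dimethoxyphenol
Product: 18 (3-bromo-2,5-dimethoxyphenoxy)(tert-butyl)dimethylsilane
Conditions: TBSCl, imidazole, DMF, rt
Reagents that add atoms: tert-butyldimethylsilyl chloride, CC(C)(C)[Si](C)(C)Cl
Why: Silylation protects the phenol against the enolate base of the next step.

Step 12
Reactants: 13 lactone ester; 18 aryl bromide
Product: 19 α-aryl lactone ester (aryl = 3-(tert-butyldimethylsilyloxy)-2,5-dimethoxyphenyl on C-6)
Conditions: LiN(SiMe3)2 (2.2 equiv), Pd(dba)2 (5 mol%), P(t-Bu)3 (10 mol%), toluene, rt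
Reagents that add atoms: none
Why: Palladium-catalysed α-arylation of an ester enolate (oxidative addition, enolate transfer, reductive elimination) forms the C6–C8 bond at the only enolisable position of 13; C-6 arises as a labile α-aryl ester centre (see assumption).

Step 13
Reactants: 19 silyl-protected aryl ester
Product: 20 phenol (aryl = 3-hydroxy-2,5-dimethoxyphenyl)
Conditions: TBAF, AcOH, THF, 0 °C
Reagents that add atoms: none
Why: Buffered fluoride cleaves the aryl silyl ether without opening the lactone.

Step 14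
Reactants: 20 phenol
Product: 22 bicyclo[2.2.2]octenone cycloadduct (16-oxo; 15,15-dimethoxy; 13-methoxy-13-ene), via o-quinone monoketal 21 (not isolated)
Conditions: PhI(OAc)2, MeOH, 0 °C; evaporation; toluene, 110 °C
Reagents that add atoms: methanol, CO
Why: Oxidative dearomatisation gives the 6,6-dimethoxycyclohexa-2,4-dienone, whose C8=C14–C13=C12 diene adds the tethered vinyl group in an intramolecular Diels–Alder reaction that closes ring B through the C6–C5–C10 tether; the tether should turn to the C-14 side away from the ketal, and the rigid lactone should let C-11 add syn to the lactone oxygen and anti to C-1, which sets C-8, C-9 and C-12.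

Step 15
Reactants: 22 cycloadduct
Product: 23 15-deoxygenated 16-ketone
Conditions: SmI2 (4.4 equiv), THF/MeOH 10:1, −78 °C
Reagents that add atoms: none
Why: SmI2 cleaves α-alkoxy ketones reductively through the samarium enolate, so both methoxy groups at C-15 go, much faster than the resulting simple ketone is reduced at −78 °C without HMPA; enol ether, esters and lactone remain.

Step 16
Reactants: 23 16-ketone
Product: 24 16-methylene enol ether
Conditions: Ph3PCH3Br, KOt-Bu, THF, 0 °C to rt
Reagents that add atoms: methyltriphenylphosphonium bromide, C[P+](c1ccccc1)(c1ccccc1)c1ccccc1.[Br-]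
Why: Wittig methylenation of the C-16 ketone by the non-stabilised ylide; esters, lactone and enol ether do not react.

Step 17
Reactants: 24 16-methylene enol ether
Product: 25 13-oxo-16-methylene bicyclo[2.2.2]octane
Conditions: 1 M aq HCl, THF, 0 °C to rt
Reagents that add atoms: water, O
Why: Acid hydrolysis of the methyl enol ether (protonation at C-14, hemiketal, loss of methanol) unveils the C-13 ketone; the β,γ-unsaturated ketone cannot move into conjugation because C-12 is a bridgehead.

Step 18
Reactants: 25 13-oxo-16-methylene bicyclo[2.2.2]octane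
Product: 26 7,18-diethyl ester of the target gibberellin
Conditions: SmI2 (3 equiv), HMPA (12 equiv), t-BuOH (3 equiv), THF, −78 to 0 °C
Reagents that add atoms: none
Why: Proposed new method: SmI2/HMPA reduces the C-13 ketone to a ketyl, which adds 3-exo-trig to C-16 of the exocyclic alkene on the neighbouring bridge (cyclopropane C12–C13–C16, radical at C-17); the cyclopropylcarbinyl radical opens by cleavage of C12–C16, so the six-membered ring C8–C14–C13–C12–C16–C15 becomes the five-membered ring D with a C-13 samarium alkoxide and the regenerated 16-methylene, and the secondary C-12 radical is reduced and protonated by t-BuOH. The closest known reactions are the homoallyl–homoallyl (cyclopropylcarbinyl) radical rearrangement of 5-methylenebicyclo[2.2.2]oct-2-yl radicals to bicyclo[3.2.1]octyl radicals and SmI2 ketyl–olefin cyclisations; new is the start from a ketyl, which leaves the bridgehead hydroxyl. Ring D is closed as a net 1,2-shift through the 3-exo-trig addition/ring-opening pair, and no other ring changes. C-13 is the only new stereocentre and the cage dictates it, since C-16 can bond only to the face of C-13 that looks at its own bridge; the C-12 stereocentre disappears. The step needs forward opening to win over reversion and over simple reduction of the ketyl: the ketyl persists without a strong proton donor whereas the C-12 alkyl radical is reduced irreversibly by SmI2/HMPA, only one alkene is homoallylic to C-13, and β-elimination from the C-12 organosamarium would need a bridgehead double bond. Esters, lactone and the isolated product alkene should not be reduced under these conditions.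

Step 19
Reactants: 26 7,18-diethyl ester of the target gibberellin
Product: 28 the target gibberellin (13-hydroxy 19,10-lactone 7,18-diacid), via ring-opened hydroxy triacid 27 (not isolated)
Conditions: NaOEt (0.3 equiv), EtOH, 60 °C; then 2 M aq KOH, 80 °C; then 1 M HCl to pH 3, 0 °C to rt
Reagents that add atoms: potassium hydroxide, [K+].[OH-]
Why: Ethoxide first equilibrates C-6 to the more stable epimer with C-7 trans to C-4 (the target configuration); saponification then cleaves both esters and opens the lactone, and acidification recloses the γ-lactone from the carboxyl group cis to the C-10 oxygen, which restores C-4 (the carboxy lactone should not decarboxylate, since its enol would be a bridgehead alkene).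

**Compound list**

1 | tert-butyl(but-3-en-1-yloxy)dimethylsilane | C=CCCO[Si](C)(C)C(C)(C)C | starting material
2 | allyl methyl carbonate | C=CCOC(=O)OC | starting material
3 | (E)-5-{[tert-butyl(dimethyl)silyl]oxy}pent-2-en-1-yl methyl carbonate | COC(=O)OC/C=C/CCO[Si](C)(C)C(C)(C)C | intermediate
4 | diethyl 2-(2,2-diethoxyethyl)propanedioate | CCOC(=O)C(CC(OCC)OCC)C(=O)OCC | starting material
5 | diethyl 2-[(3S)-5-{[tert-butyl(dimethyl)silyl]oxy}pent-1-en-3-yl]-2-(2,2-diethoxyethyl)propanedioate | C=C[C@H](CCO[Si](C)(C)C(C)(C)C)C(CC(OCC)OCC)(C(=O)OCC)C(=O)OCC | intermediate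
6 | diethyl 2-[(3R)-1-{[tert-butyl(dimethyl)silyl]oxy}-4-oxopentan-3-yl]-2-(2,2-diethoxyethyl)propanedioate | CC(=O)[C@H](CCO[Si](C)(C)C(C)(C)C)C(CC(OCC)OCC)(C(=O)OCC)C(=O)OCC | intermediate
7 | diethyl 2-[(3R)-1-{[tert-butyl(dimethyl)silyl]oxy}-4-oxopentan-3-yl]-2-(2-oxoethyl)propanedioate | CC(=O)[C@H](CCO[Si](C)(C)C(C)(C)C)C(CC=O)(C(=O)OCC)C(=O)OCC | intermediate
8 | diethyl (2R)-2-(2-{[tert-butyl(dimethyl)silyl]oxy}ethyl)-3-oxocyclohex-4-ene-1,1-dicarboxylate | O=C1C=CCC(C(=O)OCC)(C(=O)OCC)[C@H]1CCO[Si](C)(C)C(C)(C)C | intermediate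
9 | diethyl (2R)-2-(2-{[tert-butyl(dimethyl)silyl]oxy}ethyl)-3-oxocyclohexane-1,1-dicarboxylate | O=C1CCCC(C(=O)OCC)(C(=O)OCC)[C@H]1CCO[Si](C)(C)C(C)(C)C | intermediate
10 | diethyl (2R,3R)-2-(2-{[tert-butyl(dimethyl)silyl]oxy}ethyl)-3-ethenyl-3-hydroxycyclohexane-1,1-dicarboxylate, formed as its magnesium alkoxide (OH cis to the C-2 side chain) | C=C[C@]1(O)CCCC(C(=O)OCC)(C(=O)OCC)[C@H]1CCO[Si](C)(C)C(C)(C)C | intermediate
11 | ethyl 8-(2-{[tert-butyl(dimethyl)silyl]oxy}ethyl)-5-ethenyl-7-oxo-6-oxabicyclo[3.2.1]octane-1-carboxylate (C-8 side chain syn to the lactone bridge; C-4, C-5, C-10 as in the target) | C=C[C@@]12CCC[C@@](C(=O)OCC)(C(=O)O1)[C@H]2CCO[Si](C)(C)C(C)(C)C | intermediate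
12 | 2-[1-(ethoxycarbonyl)-5-ethenyl-7-oxo-6-oxabicyclo[3.2.1]octan-8-yl]acetic acid | C=C[C@@]12CCC[C@@](C(=O)OCC)(C(=O)O1)[C@H]2CC(=O)O | intermediate
13 | ethyl 2-[1-(ethoxycarbonyl)-5-ethenyl-7-oxo-6-oxabicyclo[3.2.1]octan-8-yl]acetate | C=C[C@@]12CCC[C@@](C(=O)OCC)(C(=O)O1)[C@H]2CC(=O)OCC | intermediate
14 | 3-bromo-2-hydroxy-5-methoxybenzaldehyde | COc1cc(Br)c(O)c(C=O)c1 | starting material
15 | 3-bromo-2,5-dimethoxybenzaldehyde | COc1cc(Br)c(OC)c(C=O)c1 | intermediate
16 | 3-bromo-2,5-dimethoxyphenyl formate | COc1cc(Br)c(OC)c(OC=O)c1 | intermediate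
17 | 3-bromo-2,5-dimethoxyphenol | COc1cc(Br)c(OC)c(O)c1 | intermediate
18 | (3-bromo-2,5-dimethoxyphenoxy)(tert-butyl)dimethylsilane | COc1cc(Br)c(OC)c(O[Si](C)(C)C(C)(C)C)c1 | intermediate
19 | ethyl 2-(3-{[tert-butyl(dimethyl)silyl]oxy}-2,5-dimethoxyphenyl)-2-[1-(ethoxycarbonyl)-5-ethenyl-7-oxo-6-oxabicyclo[3.2.1]octan-8-yl]acetate (C-6 as in the target) | C=C[C@@]12CCC[C@@](C(=O)OCC)(C(=O)O1)[C@H]2[C@@H](c1cc(OC)cc(O[Si](C)(C)C(C)(C)C)c1OC)C(=O)OCC | intermediate
20 | ethyl 2-(3-hydroxy-2,5-dimethoxyphenyl)-2-[1-(ethoxycarbonyl)-5-ethenyl-7-oxo-6-oxabicyclo[3.2.1]octan-8-yl]acetate | C=C[C@@]12CCC[C@@](C(=O)OCC)(C(=O)O1)[C@H]2[C@@H](c1cc(OC)cc(O)c1OC)C(=O)OCC | intermediate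
21 | o-quinone monoketal: the 3,6,6-trimethoxy-cyclohexa-2,4-dien-1-one carrying the lactone ester side chain at C-5 of the dienone | C=C[C@@]12CCC[C@@](C(=O)OCC)(C(=O)O1)[C@H]2[C@@H](C1=CC(OC)=CC(=O)C1(OC)OC)C(=O)OCC | intermediate
22 | cycloadduct: rings A, B and 19,10-lactone as in the target; bicyclo[2.2.2]octene with C-16 ketone bonded to C-12 and C-15, 15,15-dimethoxy, 13-methoxy-13(14)-ene; diethyl 7,18-diester | O=C1C(OC)(OC)[C@]23C=C(OC)[C@H]1C[C@H]2[C@@]12CCC[C@@](C(=O)OCC)(C(=O)O1)[C@H]2[C@@H]3C(=O)OCC | intermediate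
23 | as 22 but with CH2 at C-15 (16-ketone, 13-methoxy-13(14)-ene) | O=C1C[C@]23C=C(OC)[C@H]1C[C@H]2[C@@]12CCC[C@@](C(=O)OCC)(C(=O)O1)[C@H]2[C@@H]3C(=O)OCC | intermediate
24 | as 23 but with exocyclic methylene at C-16 | C=C1C[C@]23C=C(OC)[C@H]1C[C@H]2[C@@]12CCC[C@@](C(=O)OCC)(C(=O)O1)[C@H]2[C@@H]3C(=O)OCC | intermediate
25 | 13-oxo-16-methylene bicyclo[2.2.2]octane isomer of the gibberellin skeleton (C-16 on C-12), 19,10-lactone, diethyl 7,18-diester | C=C1C[C@]23CC(=O)[C@H]1C[C@H]2[C@@]12CCC[C@@](C(=O)OCC)(C(=O)O1)[C@H]2[C@@H]3C(=O)OCC | intermediate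
26 | 7,18-diethyl ester of the target gibberellin (13-hydroxy, 16-methylene, 19,10-lactone) | C=C1C[C@]23C[C@@]1(O)CC[C@H]2[C@@]12CCC[C@@](C(=O)OCC)(C(=O)O1)[C@H]2[C@@H]3C(=O)OCC | intermediate
27 | ring-opened hydroxy triacid (10-hydroxy, 4,4-dicarboxy, 7-carboxy), formed as its tripotassium salt | C=C1C[C@]23C[C@@]1(O)CC[C@H]2[C@]2(O)CCCC(C(=O)O)(C(=O)O)[C@H]2[C@@H]3C(=O)O | intermediate
28 | target gibberellin: 10,13-dihydroxy-20-norgibberell-16-ene-7,18,19-trioic acid 19,10-lactone, stereochemistry as in the SMILES | C=C1C[C@]23C[C@@]1(O)CC[C@H]2[C@@]12CCC[C@@](C(=O)O)(C(=O)O1)[C@H]2[C@@H]3C(=O)O | target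

**Step count and risks**

Total step count: 19. Longest linear sequence: 16 steps (steps 1–8 and 12–19); the aryl bromide branch (steps 9–11) has 3 steps.

Steps most likely to fail:

1. Step 18. The samarium ketyl may be reduced and protonated to the secondary C-13 alcohol, or the cyclopropylcarbinyl radical may revert, faster than the C12–C16 bond opens. The fallback uses known chemistry, sets out from 23 and returns at 26. Ketone 23 is reduced with NaBH4 (EtOH, 0 °C) to the C-16 alcohol F1. Aqueous HCl in THF hydrolyses the enol ether to the β-hydroxy ketone F2. K2CO3 in EtOH opens F2 by retro-aldol cleavage of the C12–C16 bond to the keto aldehyde F3. In the same flask dimethyl (1-diazo-2-oxopropyl)phosphonate (Ohira–Bestmann homologation) converts F3 into the alkynyl ketone F4. SmI2/HMPA/t-BuOH then closes ring D by ketyl–alkyne 5-exo-dig reductive cyclisation, in which the propargyl arm on C-8 can reach only one face of C-13, and gives 26 directly.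

2. Step 14. The facial selectivity of the cycloaddition may be poor, because in the transition state that leads to 22 the dimethyl ketal at C-15 lies next to the C-7 ester on C-6 when C-6 has the configuration of the target; dimerisation of the o-quinone monoketal may also compete. The fallback sets out from 20 and returns at 23. Saponification of the less hindered C-7 ester of 20 (LiOH, THF/H2O; acidification recloses the lactone) gives the phenol acid F5. PhI(OAc)2 in CH2Cl2 without methanol lets the carboxyl group add to C-15 and gives the lactone-bridged o-quinone ketal F6. In F6 the ketal oxygen is tied back and C-6, which equilibrates readily here, relays the facial choice, because C-15 must end cis to C-7. Heating in toluene gives the cycloadduct F7. SmI2 in THF/MeOH cleaves both C-15–O bonds and releases the keto acid F8, and EtI/K2CO3 gives 23.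

3. Step 12. Enolate transfer and reductive elimination may be slow with the β-branched enolate and the ortho-methoxy aryl bromide, so that dehalogenation or Claisen-type condensation takes over. The fallback reverses the polarity, sets out from 13 and 18 and returns at 19. Ester 13 is deprotonated (LiN(SiMe3)2, −78 °C) and brominated with NBS to the α-bromo ester F9. Bromide 18 is converted by Miyaura borylation (B2pin2, KOAc, Pd(dppf)Cl2, dioxane) into the aryl boronic ester F10. A nickel-catalysed Suzuki-type coupling of the secondary α-bromo ester (Ni(PPh3)4, K3PO4, toluene) gives 19.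

**Further compounds**

F1 | step 18 | C-16 alcohol from 23 (both C-16 epimers; the centre is lost in the retro-aldol step) | OC1C[C@]23C=C(OC)[C@H]1C[C@H]2[C@@]12CCC[C@@](C(=O)OCC)(C(=O)O1)[C@H]2[C@@H]3C(=O)OCC
F2 | step 18 | 16-hydroxy-13-oxo bicyclo[2.2.2]octane (β-hydroxy ketone) | OC1C[C@]23CC(=O)[C@H]1C[C@H]2[C@@]12CCC[C@@](C(=O)OCC)(C(=O)O1)[C@H]2[C@@H]3C(=O)OCC
F3 | step 18 | keto aldehyde: ring C cyclohexanone (C-13 ketone) with a 2-oxoethyl group on C-8 | O=CC[C@]23CC(=O)CC[C@H]2[C@@]12CCC[C@@](C(=O)OCC)(C(=O)O1)[C@H]2[C@@H]3C(=O)OCC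
F4 | step 18 | alkynyl ketone: ring C cyclohexanone with a prop-2-ynyl group on C-8 | C#CC[C@]23CC(=O)CC[C@H]2[C@@]12CCC[C@@](C(=O)OCC)(C(=O)O1)[C@H]2[C@@H]3C(=O)OCC
F5 | step 14 | 2-(3-hydroxy-2,5-dimethoxyphenyl)-2-[1-(ethoxycarbonyl)-5-ethenyl-7-oxo-6-oxabicyclo[3.2.1]octan-8-yl]acetic acid | C=C[C@@]12CCC[C@@](C(=O)OCC)(C(=O)O1)[C@H]2[C@@H](c1cc(OC)cc(O)c1OC)C(=O)O
F6 | step 14 | lactone-bridged o-quinone ketal (C-7 carboxyl bonded to C-15; C-15 also carries OMe) | C=C[C@@]12CCC[C@@](C(=O)OCC)(C(=O)O1)[C@H]2[C@@H]1C(=O)O[C@]2(OC)C(=O)C=C(OC)C=C12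
F7 | step 14 | cycloadduct with the 7,15-lactone ketal (lactone oxygen on C-15 syn to the C9–C11 bridge) | O=C1[C@]4(OC)[C@]23C=C(OC)[C@H]1C[C@H]2[C@@]12CCC[C@@](C(=O)OCC)(C(=O)O1)[C@H]2[C@@H]3C(=O)O4
F8 | step 14 | 7-carboxylic acid corresponding to 23 | O=C1C[C@]23C=C(OC)[C@H]1C[C@H]2[C@@]12CCC[C@@](C(=O)OCC)(C(=O)O1)[C@H]2[C@@H]3C(=O)O
F9 | step 12 | ethyl 2-bromo-2-[1-(ethoxycarbonyl)-5-ethenyl-7-oxo-6-oxabicyclo[3.2.1]octan-8-yl]acetate (both C-6 epimers) | C=C[C@@]12CCC[C@@](C(=O)OCC)(C(=O)O1)[C@H]2C(Br)C(=O)OCC
F10 | step 12 | tert-butyl[2,5-dimethoxy-3-(4,4,5,5-tetramethyl-1,3,2-dioxaborolan-2-yl)phenoxy]dimethylsilane | COc1cc(B2OC(C)(C)C(C)(C)O2)c(OC)c(O[Si](C)(C)C(C)(C)C)c1
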